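(The numbers in the tables come from a simulation from invented constants, and the scatter is random.)

A small charge of solid substrate, stirred in a closed flask at noon, gave readings that can be used to reckon the larger flask.

| flask | solid substrate | remark | time |
|---|---|---|---|
| noon | 5.0 × 10⁻⁴ M | run made earlier |  |
| flask | 0.0010 M |  | 30 min |

noon run (percent of the solid substrate charged)

| time / min | target / % | starting material / % |
|---|---|---|
| 0.833 | 4.4 | 14.0 |
| 2.00 | 11.9 | 14.1 |
| 4.00 | 17.1 | 15.1 |
| 6.00 | 20.6 | 14.9 |

(readings scatter by 0.5 percentage points)

- a species is counted by the solid substrate in it: one target counts as two
- given per volume of solution although it is solid: solid substrate
- the numbers in the tables scatter by 0.5 percentage points (one standard deviation)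
- candidate steps: 2 starting material <-> target; solid substrate <-> starting material
- at the start none of the solid substrate is in solution
- what has only dissolved of solid substrate counts as not reacted
- the reaction counts as stopped when no species that holds the solid substrate changes by six tenths of a point or more over the second half of the time
- starting material means what is dissolved; the solid is not counted in it

* which holds at 30 min: what has brought the reaction to rest, or that it has not come to rest (for what has run out or reacted, a solid counts together with what of it has only dissolved) (it is still moving / forward and back rates have come level / all of the solid substrate has reacted)
* how much target there is at 30 min, in percent of the solid substrate charged
* how much starting material there is at 30 min, in percent of the solid substrate charged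

*What do the noon readings show?* Target gained 16 percentage points between the first and last reading, more than starting material moved, which was 0.9 points. So dissolving keeps pace with what target takes from solution.

*What do you carry forward?* The last two noon readings average 7.50 × 10⁻⁵ M. I call this s, the held concentration: the molarity of dissolved starting material standing over undissolved solid, usually called the solubility.

*And the weak spot: is solid left?* At noon's last reading, solution held 35.5% of the charge, and this flask has twice that charge. I expect solid to remain.

*Reckon it in logarithms.* While solid stands, the share of starting material is s divided by the charge. Its logarithm is −0.824 at noon, and the larger charge takes off 0.301, which gives −1.12, or a share of 7.50%.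

*And the forecast?* It says forward and back rates have come level, with target at 12% and starting material at 7.3%: “With solid present, both concentrations at equilibrium are fixed by solubility and K, independent of the charge.” It starts from 14.5% of the noon charge, and I start from the last two readings, so its starting material stands below my 7.50%.

The flask gives forward and back rates have come level, with target at 10.8% and starting material at 7.80%.

    2 starting material ⇌ target (K = 8900 M⁻¹, k = 117 M⁻¹ s⁻¹)
    solid substrate ⇌ starting material, rate k2*(cs2 - [starting material]) while solid is left; crystals form when [starting material] > cs2 (solubility = 0.0780 mM, k = 0.0593 s⁻¹)

Over the second half of the time, no share in this flask moved by more than 0.012 points, and solid substrate stood at 81.4% at 30.0 min. Here s, read off the noon readings with their scatter, gave 7.50%, which is 0.3 points below the computed value.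

In the neighbouring flask with 2.5 × 10⁻⁴ M, the logarithm of the share rises to −0.523, so s gives 30.0%. That flask's computed result is 31.2% starting material, with 25.5% solid substrate still standing.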